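# Proposed synthesis of CNP0119373.2 by allylboration–lactonisation to a cis α-methylene lactone

## Analysis of the target

The target is a 2,3,4-trisubstituted oxolane (O1, C2–C5). C2 carries a 4-hydroxy-3-methoxyphenyl group (ring A), C3 a CH2O unit acylated by (E)-4-hydroxycinnamic acid (ring C), C4 a 4-hydroxy-3-methoxybenzyl group (ring B), and C5 is a methylene. The three contiguous stereocentres are (2S,3S,4R): the aryl group at C2 and the acyloxymethyl group at C3 are cis, and the benzyl group at C4 is trans to both. The 3,4-trans relationship is the thermodynamically preferred one, but the 2,3-cis relationship is not. C2 is a benzylic ether carbon para to an oxygen substituent, so acid (benzylic cation) or base acting on a free phenol (quinone methide) can break the C2–O1 bond and return the 2,3-trans isomer. Further sensitive groups are the three free phenols and the cinnamate ester, whose E-alkene rules out hydrogenation and hydrogenolytic deprotection; the benzylic C2–O bond is itself open to hydrogenolysis. The difficulty is therefore to set the cis C2/C3 pair under kinetic and absolute control, to carry it unchanged to the end, and to acylate one primary alcohol beside phenols. The plan rests on one feature: O1–C2(aryl)–C3(CH2O) with cis substituents, extended by C4 and C5, is the skeleton of a cis γ-aryl-β-(oxymethyl)-γ-butyrolactone once C5 is a carbonyl and C4 carries an exocyclic methylene. That lactone is what an aryl aldehyde and a γ-substituted 2-(methoxycarbonyl)allylboronate form in one step, and its methylene is the point of attachment for ring B.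

## Retrosynthetic reasoning

**Ester C–O bond (20 ⇒ 18 + 19).** The cinnamate is cut first, because it would not survive the hydride and organometallic steps that build the ring. The forward reaction must acylate the single primary hydroxyl of 18 beside phenols without acid or strong base. A redox condensation in which the carboxylate of 19 is the nucleophile meets this, and no stereocentre is involved.

**Silyl ethers (18 ⇒ 17).** The phenols of rings A and B are masked as triisopropylsilyl ethers and the primary alcohol as a tert-butyldimethylsilyl ether. The para oxygen of ring A must stay capped whenever base is present, so that no phenoxide can expel the benzylic oxygen at C2. The bulkier silyl group is chosen for the phenols because it should withstand amidine base, hydride and alkoxide. All three groups fall in one fluoride operation.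

**O1–C5 bond (17 ⇒ 15, through 16).** The ring is opened at O1–C5 and not at O1–C2. Closure then is a substitution at the primary carbon C5 with the benzylic oxygen as nucleophile, so the C2–O bond made in the key step is never broken. Closing in the other sense would make C2 the electrophile and scramble it.

**Oxidation level of C5 (15 ⇒ 14).** Raising C5 to a lactone carbonyl ties C2 and C3 into a ring and makes the hydrogen at C4 acidic. The forward step is a plain hydride reduction.

**Configuration at C4 (14 ⇒ 13).** The benzyl group trans to the cis C2/C3 pair is the stable arrangement, so C4 needs no kinetic control; equilibration of the epimer mixture 13 should converge on 14.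

**Benzylic carbon–ring B bond (13 ⇒ 10 + 12).** Cutting between the CH2 on C4 and ring B leaves an α-methylene lactone, the direct product of the key step. The forward reaction is a rhodium-catalysed conjugate arylation with the boronate 12, which comes from the phenol 11 by silylation.

**C2–C3 and O1–C5 acyl bonds (10 ⇒ 2 + 8).** This is the key disconnection. Both bonds, the ring and the two stereocentres C2 and C3 arise from aldehyde 2 and allylboronate 8. The forward reaction has to deliver the syn adduct, on one aldehyde face, and close the lactone without ionising the new benzylic C–O bond.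

**Allylboronate (8 ⇒ 6 + 7; 6 ⇒ 5 ⇒ 3 + 4) and aldehyde (2 ⇒ 1).** The C–B bond is cut with allylic transposition back to the acetate 6 and the diboron 7. The acetate comes from the Baylis–Hillman adduct 5 of acrylate 3 and aldehyde 4, which brings in C3, its CH2O group, C4 and C5. Aldehyde 2 is silylated vanillin 1.

## Alternatives that were turned down

Alternative 1: The ring is cut at C2–C3 and C4–C5 at once. O1 with C2 (ring A) and C5 becomes a carbonyl ylide, and C3–C4 becomes an (E)-alkene bearing an acyl group at C3 and the ring-B benzyl group at C4. In the forward step, fluoride-induced 1,3-desilylation of the α-chloro benzyl (trimethylsilyl)methyl ether A2 releases the non-stabilised ylide. This is trapped by the (E)-N-enoyl camphorsultam A3 to give the 2,3-cis-3,4-trans oxolane-3-carbonyl sultam A1.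
- For: it is the most convergent plan. The whole ring and all three stereocentres form in one step, 3,4-trans follows stereospecifically from the alkene geometry, and reductive removal of the auxiliary gives the CH2OH group directly. On step economy it is clearly stronger than the chosen route, which has to open and re-close the ring.
- Against: the 2,3-cis relationship needs an endo approach of the aryl terminus to the acyl group. A short-lived, non-stabilised ylide has no organising element for this, so cis/trans mixtures are to be expected, with no thermodynamic correction available since cis is the less stable isomer. A2 is an α-chloro ether of a para-alkoxybenzaldehyde and should ionise and hydrolyse very easily. The γ-CH2 of A3 is both allylic and benzylic and may deconjugate to the styrene under basic fluoride. The β-substituted dipolarophile is slow compared with the lifetime of the ylide.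
- Comparison: the chosen route gives up convergence and in return sets the critical C2/C3 pair in a closed chair.

Alternative 2: The carbon on C3 is traced back to a cyclopropane fused across C2–C3 of the enantiopure 5-aryl-3-(arylmethyl)-2,3-dihydrofuran A5. In the forward step a zinc carbenoid (Simmons–Smith conditions) adds to the enol ether on the face opposite the C4 benzyl group, giving the 2-oxabicyclo[3.1.0]hexane A4.
- For: an electron-rich enol ether is an ideal substrate and the facial bias from the adjacent C4 substituent is well understood, so 3,4-trans is set reliably. The oxolane with both aryl groups is present from the start and is never opened; on these two points it is as strong as or stronger than the chosen route.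
- Against: A4 has neither the hydrogen at C2 nor an oxygen on the new carbon. The C2–CH2 bond of the cyclopropane must be cleaved by an electrophile that ends up as oxygen (a mercury salt or a halonium ion followed by substitution); protonolysis would give a C3 methyl group. The aryl-stabilised oxocarbenium ion at C2 must then be reduced. C2 is thus set late in a cationic manifold, where the C3 substituent directs hydride to give cis and the C4 benzyl group on the same face opposes it. A5 also needs an enantioselective synthesis of its own.
- Comparison: the chosen route sets C2 and C3 together in one organised transition state and leaves only C4 to thermodynamic control.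

Alternative 3: The bonds from C4 to its benzylic carbon and from C3 to its CH2O carbon are cut. In the forward step the lithio derivative of 2-aryl-1,3-dithiane A8 adds to C4 of (5R)-5-(menthyloxy)furan-2(5H)-one A7 anti to the menthyloxy group, and the enolate is alkylated at C3 by benzyl chloromethyl ether A9. This gives the all-trans lactone A6.
- For: tandem conjugate addition–alkylation on this butenolide gives very dependable anti,anti control and crystalline diastereomers, and the absolute configuration comes from a stoichiometric auxiliary. For certainty of absolute and relative control at C3/C4 it is stronger than the chosen route.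
- Against: in A6 the carbon that must become C2 is still a lactone carbonyl and C5 is an acetal. Ring A has to be added to the carbonyl and the resulting hemiketal reduced, so C2 is again set late through an oxocarbenium ion, where the 2,3-trans isomer is a likely outcome. The acetal must be reduced under Lewis acid, the dithiane removed with Raney Ni, and the benzyl ethers cleaved by hydrogenolysis next to a benzylic ring C–O bond and before any cinnamate can be present. It is the longest of the four plans.
- Comparison: the chosen route places ring A and the cis relationship in the first ring-forming step.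

Key step: step 5

## Route

Locants C2–C5 without comment refer to the oxolane of the target. In the lactone names, C2 is the carbonyl (target C5), C3 the α-carbon (target C4), C4 the β-carbon (target C3) and C5 the aryl-bearing carbon (target C2).

Assumption: the (S)-configured phosphoric acid is taken to expose the si face of aldehyde 2, the sense known for allyl and (Z)-crotyl pinacolboronates with aryl aldehydes; should boronate 8 reverse it, the (R)-acid is used and nothing else changes.

Step 1
Reactants: 1 vanillin
Product: 2 3-methoxy-4-(triisopropylsilyloxy)benzaldehyde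
Conditions: TIPSCl, imidazole, DMF, rt
Reagents that add atoms: chlorotriisopropylsilane (TIPSCl), CC(C)[Si](Cl)(C(C)C)C(C)C
Why: Silylation of a phenol; the triisopropylsilyl ether is preferred to a smaller silyl group because it must survive amidine base, LiAlH4 and alkoxide later, and its loss on ring A in base would open a quinone-methide path that destroys C2.

Step 2
Reactants: 3 methyl acrylate; 4 (tert-butyldimethylsilyloxy)acetaldehyde
Product: 5 methyl 4-(tert-butyldimethylsilyloxy)-3-hydroxy-2-methylidenebutanoate (racemic)
Conditions: DABCO (0.5 equiv.), 3 (3 equiv.), neat, rt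
Reagents that add atoms: none
Why: Baylis–Hillman reaction; α-alkoxy aldehydes are reactive acceptors for the amine–acrylate zwitterion, and the racemic carbinol centre is removed in step 4.

Step 3
Reactants: 5 methyl 4-(tert-butyldimethylsilyloxy)-3-hydroxy-2-methylidenebutanoate
Product: 6 methyl 3-acetoxy-4-(tert-butyldimethylsilyloxy)-2-methylidenebutanoate (racemic)
Conditions: Ac2O, pyridine, DMAP (cat.), CH2Cl2, 0 °C → rt
Reagents that add atoms: acetic anhydride, CC(=O)OC(C)=O
Why: Acylation of a secondary alcohol, which installs the allylic leaving group for the transposition.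

Step 4
Reactants: 6 methyl 3-acetoxy-4-(tert-butyldimethylsilyloxy)-2-methylidenebutanoate; 7 bis(pinacolato)diboron
Product: 8 methyl (E)-4-(tert-butyldimethylsilyloxy)-2-[(4,4,5,5-tetramethyl-1,3,2-dioxaborolan-2-yl)methyl]but-2-enoate (CH2OSi cis to CH2B)
Conditions: CuCl (10 mol%), LiCl, KOAc, DMF, rt
Reagents that add atoms: none
Why: Copper-mediated SN2' borylation of a Baylis–Hillman acetate (Hosomi–Miyaura type): a boryl–copper species adds to the acrylate terminus and acetate is eliminated. The alkene is expected with CH2OSi trans to the ester, hence cis to CH2B, as in other SN2' substitutions of acrylate-derived Baylis–Hillman acetates; any minor isomer is removed by chromatography because this geometry is carried into the key step.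

Step 5
Reactants: 2 3-methoxy-4-(triisopropylsilyloxy)benzaldehyde; 8 methyl (E)-4-(tert-butyldimethylsilyloxy)-2-[(4,4,5,5-tetramethyl-1,3,2-dioxaborolan-2-yl)methyl]but-2-enoate
Product: 10 (4S,5S)-4-[(tert-butyldimethylsilyloxy)methyl]-5-[3-methoxy-4-(triisopropylsilyloxy)phenyl]-3-methylideneoxolan-2-one, via syn homoallylic pinacol borate 9 (not isolated)
Conditions: (S)-TRIP [(S)-3,3'-bis(2,4,6-triisopropylphenyl)-1,1'-binaphthyl-2,2'-diyl hydrogen phosphate] (10 mol%), 8 (1.2 equiv.), PhMe, −20 °C → rt; then pyridinium p-toluenesulfonate (10 mol%), rt
Reagents that add atoms: none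
Why: The phosphoric acid hydrogen-bonds to a dioxaborolane oxygen of 8 and, through its P=O group, to the formyl C–H of 2, so that the two meet in a closed six-membered chair (B, the aldehyde O and C, and the three allyl carbons) with the aryl group equatorial and the CH2OSi group, cis to CH2B on the alkene, forced axial; this forms the C2–C3 bond and gives the syn borate 9. The closest known reaction type is the acid-catalysed allylboration of aldehydes with 2-(alkoxycarbonyl)allylboronates, which gives α-methylene-γ-butyrolactones with transfer of the boronate geometry, run here with a chiral BINOL-derived phosphoric acid as in enantioselective allyl- and crotylboration of aryl aldehydes. The ring closes by 5-exo-trig acyl substitution: the borate oxygen of 9 attacks the neighbouring ester carbonyl and methoxide passes to boron, which makes the O1–C5 acyl bond. C3 is set relative to C2 by the chair (syn in the chain equals cis on the ring), and C2 is set absolutely by the catalyst, whose 2,4,6-triisopropylphenyl groups should leave only the si face of the bound aldehyde open. The step needs syn diastereoselection, si-face selection and no ionisation of the new benzylic C–O bond. The first rests on the geometrical purity of 8, the second on the fact that this ester-deactivated boronate has practically no uncatalysed reaction at these temperatures, and the third on closing the lactone with weak acids only, never triflic acid or metal triflates, which are known to turn such adducts of electron-rich aldehydes into trans lactones through the benzylic cation. The silyl ether on the side chain leaves a single oxygen free for ring closure, so only the γ-aryl lactone can form.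

Step 6
Reactants: 11 2-methoxy-4-(4,4,5,5-tetramethyl-1,3,2-dioxaborolan-2-yl)phenol
Product: 12 2-[3-methoxy-4-(triisopropylsilyloxy)phenyl]-4,4,5,5-tetramethyl-1,3,2-dioxaborolane
Conditions: TIPSCl, imidazole, DMF, rt
Reagents that add atoms: chlorotriisopropylsilane (TIPSCl), CC(C)[Si](Cl)(C(C)C)C(C)C
Why: Silylation of a phenol beside an inert pinacol boronate; capping the para oxygen slows protodeboronation and gives ring B the same protecting group as ring A.

Step 7
Reactants: 10 (4S,5S)-4-[(tert-butyldimethylsilyloxy)methyl]-5-[3-methoxy-4-(triisopropylsilyloxy)phenyl]-3-methylideneoxolan-2-one; 12 2-[3-methoxy-4-(triisopropylsilyloxy)phenyl]-4,4,5,5-tetramethyl-1,3,2-dioxaborolane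
Product: 13 (4S,5S)-4-[(tert-butyldimethylsilyloxy)methyl]-5-[3-methoxy-4-(triisopropylsilyloxy)phenyl]-3-{[3-methoxy-4-(triisopropylsilyloxy)phenyl]methyl}oxolan-2-one (mixture of C3 epimers)
Conditions: [Rh(cod)OH]2 (3 mol%), 12 (2 equiv.), dioxane/H2O 10:1, 50 °C
Reagents that add atoms: none
Why: Hayashi–Miyaura-type 1,4-addition: the aryl–rhodium species formed by transmetalation of 12 with the hydroxo-rhodium complex delivers its aryl group to the terminus of the exocyclic methylene, and water protonates the rhodium enolate. The lactone C3 centre (target C4) forms without control, which is acceptable because step 8 equilibrates it.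

Step 8
Reactants: 13 (4S,5S)-4-[(tert-butyldimethylsilyloxy)methyl]-5-[3-methoxy-4-(triisopropylsilyloxy)phenyl]-3-{[3-methoxy-4-(triisopropylsilyloxy)phenyl]methyl}oxolan-2-one (mixture of C3 epimers)
Product: 14 (3R,4S,5S)-4-[(tert-butyldimethylsilyloxy)methyl]-5-[3-methoxy-4-(triisopropylsilyloxy)phenyl]-3-{[3-methoxy-4-(triisopropylsilyloxy)phenyl]methyl}oxolan-2-one
Conditions: DBU (0.5 equiv.), PhMe, rt → 50 °C
Reagents that add atoms: none
Why: Base-mediated epimerisation α to the lactone carbonyl under thermodynamic control: the epimer with the benzyl group trans to the neighbouring CH2OSi group avoids an all-cis trisubstituted ring and should dominate. The lactone C4 and C5 carry no acidic hydrogen, and the intact silyl ether on ring A keeps the benzylic C–O bond from being expelled.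

Step 9
Reactants: 14 (3R,4S,5S)-4-[(tert-butyldimethylsilyloxy)methyl]-5-[3-methoxy-4-(triisopropylsilyloxy)phenyl]-3-{[3-methoxy-4-(triisopropylsilyloxy)phenyl]methyl}oxolan-2-one
Product: 15 (1S,2S,3R)-2-[(tert-butyldimethylsilyloxy)methyl]-1-[3-methoxy-4-(triisopropylsilyloxy)phenyl]-3-{[3-methoxy-4-(triisopropylsilyloxy)phenyl]methyl}butane-1,4-diol
Conditions: LiAlH4, THF, 0 °C; then H2O, aq. NaOH
Reagents that add atoms: none
Why: Hydride reduction of a lactone to the 1,4-diol; no stereocentre is touched and hindered aryl and alkyl silyl ethers tolerate LiAlH4 at 0 °C.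

Step 10
Reactants: 15 (1S,2S,3R)-2-[(tert-butyldimethylsilyloxy)methyl]-1-[3-methoxy-4-(triisopropylsilyloxy)phenyl]-3-{[3-methoxy-4-(triisopropylsilyloxy)phenyl]methyl}butane-1,4-diol
Product: 17 (2S,3S,4R)-3-[(tert-butyldimethylsilyloxy)methyl]-2-[3-methoxy-4-(triisopropylsilyloxy)phenyl]-4-{[3-methoxy-4-(triisopropylsilyloxy)phenyl]methyl}oxolane, via primary monotosylate 16 (not isolated)
Conditions: TsCl (1.1 equiv.), Et3N, DMAP (cat.), CH2Cl2, 0 °C; then KOtBu, THF, 0 °C
Reagents that add atoms: none
Why: Selective sulfonylation of the unhindered primary hydroxyl over the hindered secondary benzylic one, then intramolecular Williamson etherification (5-exo-tet) re-forms O1–C5. The benzylic oxygen is the nucleophile, so the C2–O bond is not broken and C2 keeps its configuration.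

Step 11
Reactants: 17 (2S,3S,4R)-3-[(tert-butyldimethylsilyloxy)methyl]-2-[3-methoxy-4-(triisopropylsilyloxy)phenyl]-4-{[3-methoxy-4-(triisopropylsilyloxy)phenyl]methyl}oxolane
Product: 18 4-[(2S,3S,4R)-4-[(4-hydroxy-3-methoxyphenyl)methyl]-3-(hydroxymethyl)oxolan-2-yl]-2-methoxyphenol
Conditions: Bu4NF (3.5 equiv.), AcOH (3.5 equiv.), THF, 0 °C → rt
Reagents that add atoms: none
Why: Fluoride cleavage of the two aryl silyl ethers and the primary alkyl silyl ether; acetic acid buffers the phenoxides so that the para-hydroxybenzyl ether at C2 is exposed to neither strong base nor acid.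

Step 12
Reactants: 18 4-[(2S,3S,4R)-4-[(4-hydroxy-3-methoxyphenyl)methyl]-3-(hydroxymethyl)oxolan-2-yl]-2-methoxyphenol; 19 (E)-3-(4-hydroxyphenyl)prop-2-enoic acid (p-coumaric acid)
Product: 20 [(2S,3S,4R)-2-(4-hydroxy-3-methoxyphenyl)-4-[(4-hydroxy-3-methoxyphenyl)methyl]oxolan-3-yl]methyl (E)-3-(4-hydroxyphenyl)prop-2-enoate (target)
Conditions: 19 (1.2 equiv.), PPh3, DIAD, THF, 0 °C → rt
Reagents that add atoms: none
Why: Mitsunobu esterification: the only aliphatic hydroxyl is activated as an alkoxyphosphonium ion and displaced at its primary carbon by the carboxylate. The carboxylic acid is several pKa units more acidic than the phenols, so it alone is deprotonated by the betaine, which is the basis of the known chemoselective Mitsunobu esterification of phenolic acids without phenol protection; conditions are near neutral and the E-alkene is untouched.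

## Compound list

1 | vanillin (4-hydroxy-3-methoxybenzaldehyde) | COc1cc(C=O)ccc1O | starting material
2 | 3-methoxy-4-(triisopropylsilyloxy)benzaldehyde | COc1cc(C=O)ccc1O[Si](C(C)C)(C(C)C)C(C)C | intermediate
3 | methyl acrylate | COC(=O)C=C | starting material
4 | (tert-butyldimethylsilyloxy)acetaldehyde | O=CCO[Si](C)(C)C(C)(C)C | starting material
5 | methyl 4-(tert-butyldimethylsilyloxy)-3-hydroxy-2-methylidenebutanoate (racemic) | COC(=O)C(=C)C(O)CO[Si](C)(C)C(C)(C)C | intermediate
6 | methyl 3-acetoxy-4-(tert-butyldimethylsilyloxy)-2-methylidenebutanoate (racemic) | COC(=O)C(=C)C(OC(C)=O)CO[Si](C)(C)C(C)(C)C | intermediate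
7 | bis(pinacolato)diboron | CC1(C)OB(OC1(C)C)B1OC(C)(C)C(C)(C)O1 | starting material
8 | methyl (E)-4-(tert-butyldimethylsilyloxy)-2-[(4,4,5,5-tetramethyl-1,3,2-dioxaborolan-2-yl)methyl]but-2-enoate | COC(=O)/C(CB1OC(C)(C)C(C)(C)O1)=C/CO[Si](C)(C)C(C)(C)C | intermediate
9 | methyl (3S,4S)-3-[(tert-butyldimethylsilyloxy)methyl]-4-[3-methoxy-4-(triisopropylsilyloxy)phenyl]-2-methylidene-4-[(4,4,5,5-tetramethyl-1,3,2-dioxaborolan-2-yl)oxy]butanoate (formed in the flask) | COC(=O)C(=C)[C@@H](CO[Si](C)(C)C(C)(C)C)[C@H](OB1OC(C)(C)C(C)(C)O1)c1ccc(O[Si](C(C)C)(C(C)C)C(C)C)c(OC)c1 | intermediate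
10 | (4S,5S)-4-[(tert-butyldimethylsilyloxy)methyl]-5-[3-methoxy-4-(triisopropylsilyloxy)phenyl]-3-methylideneoxolan-2-one | C=C1C(=O)O[C@H](c2ccc(O[Si](C(C)C)(C(C)C)C(C)C)c(OC)c2)[C@@H]1CO[Si](C)(C)C(C)(C)C | intermediate
11 | 2-methoxy-4-(4,4,5,5-tetramethyl-1,3,2-dioxaborolan-2-yl)phenol | COc1cc(B2OC(C)(C)C(C)(C)O2)ccc1O | starting material
12 | 2-[3-methoxy-4-(triisopropylsilyloxy)phenyl]-4,4,5,5-tetramethyl-1,3,2-dioxaborolane | COc1cc(B2OC(C)(C)C(C)(C)O2)ccc1O[Si](C(C)C)(C(C)C)C(C)C | intermediate
13 | (4S,5S)-4-[(tert-butyldimethylsilyloxy)methyl]-5-[3-methoxy-4-(triisopropylsilyloxy)phenyl]-3-{[3-methoxy-4-(triisopropylsilyloxy)phenyl]methyl}oxolan-2-one, mixture of epimers at C3 (centre left open in the SMILES) | COc1cc(CC2C(=O)O[C@H](c3ccc(O[Si](C(C)C)(C(C)C)C(C)C)c(OC)c3)[C@@H]2CO[Si](C)(C)C(C)(C)C)ccc1O[Si](C(C)C)(C(C)C)C(C)C | intermediate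
14 | (3R,4S,5S)-4-[(tert-butyldimethylsilyloxy)methyl]-5-[3-methoxy-4-(triisopropylsilyloxy)phenyl]-3-{[3-methoxy-4-(triisopropylsilyloxy)phenyl]methyl}oxolan-2-one | COc1cc(C[C@H]2C(=O)O[C@H](c3ccc(O[Si](C(C)C)(C(C)C)C(C)C)c(OC)c3)[C@@H]2CO[Si](C)(C)C(C)(C)C)ccc1O[Si](C(C)C)(C(C)C)C(C)C | intermediate
15 | (1S,2S,3R)-2-[(tert-butyldimethylsilyloxy)methyl]-1-[3-methoxy-4-(triisopropylsilyloxy)phenyl]-3-{[3-methoxy-4-(triisopropylsilyloxy)phenyl]methyl}butane-1,4-diol | COc1cc(C[C@@H](CO)[C@@H](CO[Si](C)(C)C(C)(C)C)[C@H](O)c2ccc(O[Si](C(C)C)(C(C)C)C(C)C)c(OC)c2)ccc1O[Si](C(C)C)(C(C)C)C(C)C | intermediate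
16 | (2R,3S,4S)-3-[(tert-butyldimethylsilyloxy)methyl]-4-hydroxy-4-[3-methoxy-4-(triisopropylsilyloxy)phenyl]-2-{[3-methoxy-4-(triisopropylsilyloxy)phenyl]methyl}butyl 4-methylbenzenesulfonate (formed in the flask) | COc1cc(C[C@@H](COS(=O)(=O)c2ccc(C)cc2)[C@@H](CO[Si](C)(C)C(C)(C)C)[C@H](O)c2ccc(O[Si](C(C)C)(C(C)C)C(C)C)c(OC)c2)ccc1O[Si](C(C)C)(C(C)C)C(C)C | intermediate
17 | (2S,3S,4R)-3-[(tert-butyldimethylsilyloxy)methyl]-2-[3-methoxy-4-(triisopropylsilyloxy)phenyl]-4-{[3-methoxy-4-(triisopropylsilyloxy)phenyl]methyl}oxolane | COc1cc(C[C@H]2CO[C@H](c3ccc(O[Si](C(C)C)(C(C)C)C(C)C)c(OC)c3)[C@@H]2CO[Si](C)(C)C(C)(C)C)ccc1O[Si](C(C)C)(C(C)C)C(C)C | intermediate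
18 | 4-[(2S,3S,4R)-4-[(4-hydroxy-3-methoxyphenyl)methyl]-3-(hydroxymethyl)oxolan-2-yl]-2-methoxyphenol | COc1cc(C[C@H]2CO[C@H](c3ccc(O)c(OC)c3)[C@@H]2CO)ccc1O | intermediate
19 | (E)-3-(4-hydroxyphenyl)prop-2-enoic acid (p-coumaric acid) | OC(=O)/C=C/c1ccc(O)cc1 | starting material
20 | [(2S,3S,4R)-2-(4-hydroxy-3-methoxyphenyl)-4-[(4-hydroxy-3-methoxyphenyl)methyl]oxolan-3-yl]methyl (E)-3-(4-hydroxyphenyl)prop-2-enoate | COc1cc(C[C@H]2CO[C@H](c3ccc(O)c(OC)c3)[C@@H]2COC(=O)/C=C/c2ccc(O)cc2)ccc1O | target

## Step count and least certain steps

Total: 12 steps. Longest linear sequence: 10 steps (steps 2, 3, 4, 5, 7, 8, 9, 10, 11, 12, from 3 and 4); steps 1 and 6 are one-step side branches.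

**Step 5 (key step).** Two things are most likely to go wrong.
- The syn/cis relationship may be lost by acid-promoted ionisation of the newly formed benzylic C–O bond during lactonisation, since the para-silyloxy, meta-methoxy ring stabilises the cation, followed by re-closure to the more stable trans lactone.
- Turnover of the ester-deactivated boronate with an electron-rich aldehyde may be slow, and warming to compensate would erode the facial selectivity.

The fallback moves the chirality onto boron and uses no added acid. It sets out from 8: KHF2 in aqueous methanol should give the potassium trifluoroborate F1, and Me3SiCl as fluoride acceptor with diisopropyl (2R,3R)-tartrate should convert it into the tartrate allylboronate F2. This more Lewis-acidic boronate should add to 2 in toluene at −20 °C to rt through the same chair without a catalyst, with the tartrate directing si-face attack by analogy with the parent tartrate allyl- and crotylboronates. Aqueous work-up gives the syn hydroxy ester F3, which is closed by warming in toluene with a neutral bifunctional catalyst such as 2-hydroxypyridine. The fallback returns to the route at 10. A lower enantiomeric purity is to be expected with an aryl aldehyde and would be raised by crystallisation at 15 or 18.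

**Step 7.** Protodeboronation of the electron-rich aryl boronate may outrun transmetalation, or β-hydride elimination from the rhodium enolate may divert material to the benzylidene lactone. The fallback replaces rhodium catalysis by organocopper chemistry and sets out from 10. Commercial 4-bromo-2-methoxyphenol is silylated to (4-bromo-2-methoxyphenoxy)triisopropylsilane F4 and converted with magnesium in THF into the aryl Grignard reagent F5. This is added to 10 with CuBr·SMe2 (cat.) in THF at −78 °C and the enolate is quenched with aqueous NH4Cl. It returns at 13, which is equilibrated as in step 8.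

**Step 10.** Under alkoxide conditions the tert-butyldimethylsilyl group may migrate from the primary oxygen to the neighbouring benzylic alkoxide before ring closure, after which the freed primary alkoxide would close a different oxolane. Sulfonylation of the benzylic hydroxyl, with ionisation at C2, is the second possible failure. The fallback never opens the ring and sets out from 14. i-Bu2AlH in CH2Cl2 at −78 °C should give the lactol F6 as an anomeric mixture, and Et3SiH with BF3·OEt2 at −78 °C should reduce the oxocarbenium ion at C5 to the methylene. It returns at 17. The brief exposure to Lewis acid at low temperature is accepted because ionisation of the lactol carbon should be much faster than that of the benzylic C2–O bond.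

**Step 12.** The guaiacyl phenols of 18 may compete as nucleophiles toward the activated primary carbon, giving aryl ethers and oligomers, and the triphenolic product may be hard to separate from the phosphine oxide. The fallback changes the order of deprotection and acylation and sets out from 17. HF·pyridine buffered with pyridine in THF at 0 °C should remove only the primary alkyl silyl ether and give the bis-silylated alcohol F7. Mitsunobu esterification of F7 with 19 (PPh3, DIAD, THF), in which the only free phenol is that of the acid itself, should give the bis-silylated coumarate F8. Bu4NF buffered with AcOH then removes the two aryl silyl groups. It returns at 20.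

## Further compounds

F1 | step 5 | potassium (E)-[4-(tert-butyldimethylsilyloxy)-2-(methoxycarbonyl)but-2-en-1-yl]trifluoroborate | COC(=O)/C(C[B-](F)(F)F)=C/CO[Si](C)(C)C(C)(C)C.[K+]
F2 | step 5 | diisopropyl (4R,5R)-2-[(E)-4-(tert-butyldimethylsilyloxy)-2-(methoxycarbonyl)but-2-en-1-yl]-1,3,2-dioxaborolane-4,5-dicarboxylate | COC(=O)/C(CB1O[C@@H](C(=O)OC(C)C)[C@H](C(=O)OC(C)C)O1)=C/CO[Si](C)(C)C(C)(C)C
F3 | step 5 | methyl (3S,4S)-3-[(tert-butyldimethylsilyloxy)methyl]-4-hydroxy-4-[3-methoxy-4-(triisopropylsilyloxy)phenyl]-2-methylidenebutanoate | COC(=O)C(=C)[C@@H](CO[Si](C)(C)C(C)(C)C)[C@H](O)c1ccc(O[Si](C(C)C)(C(C)C)C(C)C)c(OC)c1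
F4 | step 7 | (4-bromo-2-methoxyphenoxy)triisopropylsilane | COc1cc(Br)ccc1O[Si](C(C)C)(C(C)C)C(C)C
F5 | step 7 | [3-methoxy-4-(triisopropylsilyloxy)phenyl]magnesium bromide | COc1cc([Mg]Br)ccc1O[Si](C(C)C)(C(C)C)C(C)C
F6 | step 10 | (3R,4S,5S)-4-[(tert-butyldimethylsilyloxy)methyl]-5-[3-methoxy-4-(triisopropylsilyloxy)phenyl]-3-{[3-methoxy-4-(triisopropylsilyloxy)phenyl]methyl}oxolan-2-ol (anomeric mixture) | COc1cc(C[C@H]2C(O)O[C@H](c3ccc(O[Si](C(C)C)(C(C)C)C(C)C)c(OC)c3)[C@@H]2CO[Si](C)(C)C(C)(C)C)ccc1O[Si](C(C)C)(C(C)C)C(C)C
F7 | step 12 | [(2S,3S,4R)-2-[3-methoxy-4-(triisopropylsilyloxy)phenyl]-4-{[3-methoxy-4-(triisopropylsilyloxy)phenyl]methyl}oxolan-3-yl]methanol | COc1cc(C[C@H]2CO[C@H](c3ccc(O[Si](C(C)C)(C(C)C)C(C)C)c(OC)c3)[C@@H]2CO)ccc1O[Si](C(C)C)(C(C)C)C(C)C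
F8 | step 12 | [(2S,3S,4R)-2-[3-methoxy-4-(triisopropylsilyloxy)phenyl]-4-{[3-methoxy-4-(triisopropylsilyloxy)phenyl]methyl}oxolan-3-yl]methyl (E)-3-(4-hydroxyphenyl)prop-2-enoate | COc1cc(C[C@H]2CO[C@H](c3ccc(O[Si](C(C)C)(C(C)C)C(C)C)c(OC)c3)[C@@H]2COC(=O)/C=C/c2ccc(O)cc2)ccc1O[Si](C(C)C)(C(C)C)C(C)C
A1 | alternative 1 | 2,3-cis-3,4-trans N-{[2-(4-allyloxy-3-methoxyphenyl)-4-(4-allyloxy-3-methoxybenzyl)oxolan-3-yl]carbonyl}camphorsultam | O=S1(=O)C[C@]23CC[C@H](C2(C)C)C[C@@H]3N1C(=O)[C@@H]1[C@@H](Cc2ccc(OCC=C)c(OC)c2)CO[C@@H]1c1ccc(OCC=C)c(OC)c1
A2 | alternative 1 | {[chloro(4-allyloxy-3-methoxyphenyl)methoxy]methyl}trimethylsilane (racemic) | C=CCOc1ccc(C(Cl)OC[Si](C)(C)C)cc1OC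
A3 | alternative 1 | N-[(E)-4-(4-allyloxy-3-methoxyphenyl)but-2-enoyl]camphorsultam | O=S1(=O)C[C@]23CC[C@H](C2(C)C)C[C@@H]3N1C(=O)/C=C/Cc1ccc(OCC=C)c(OC)c1
A4 | alternative 2 | 1-[4-(tert-butyldimethylsilyloxy)-3-methoxyphenyl]-4-{[4-(tert-butyldimethylsilyloxy)-3-methoxyphenyl]methyl}-2-oxabicyclo[3.1.0]hexane, cyclopropane anti to benzyl | COc1cc(C[C@H]2CO[C@]3(c4ccc(O[Si](C)(C)C(C)(C)C)c(OC)c4)C[C@H]23)ccc1O[Si](C)(C)C(C)(C)C
A5 | alternative 2 | (3R)-5-[4-(tert-butyldimethylsilyloxy)-3-methoxyphenyl]-3-{[4-(tert-butyldimethylsilyloxy)-3-methoxyphenyl]methyl}-2,3-dihydrofuran | COc1cc(C[C@H]2COC(c3ccc(O[Si](C)(C)C(C)(C)C)c(OC)c3)=C2)ccc1O[Si](C)(C)C(C)(C)C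
A6 | alternative 3 | all-trans 3-(benzyloxymethyl)-4-[2-(4-benzyloxy-3-methoxyphenyl)-1,3-dithian-2-yl]-5-(menthyloxy)oxolan-2-one | COc1cc(C2(SCCCS2)[C@H]2[C@H](O[C@@H]3C[C@H](C)CC[C@H]3C(C)C)OC(=O)[C@@H]2COCc2ccccc2)ccc1OCc1ccccc1
A7 | alternative 3 | (5R)-5-[(1R,2S,5R)-menthyloxy]furan-2(5H)-one | O=C1C=C[C@H](O[C@@H]2C[C@H](C)CC[C@H]2C(C)C)O1
A8 | alternative 3 | 2-(4-benzyloxy-3-methoxyphenyl)-1,3-dithiane | COc1cc(C2SCCCS2)ccc1OCc1ccccc1
A9 | alternative 3 | benzyl chloromethyl ether | ClCOCc1ccccc1
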